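**Retrosynthetic overview**

1. Botryotin E ⇐ desilylation, acetate opening of a C12 spiro-epoxide and Corey–Chaykovsky epoxidation of the C12 ketone ⇐ tetracyclic ketone 18.
2. 18 ⇐ iodo chloro enone 15 in one operation: the C16–C12 bond closes ring D across ring C (bicyclo[2.2.2] alkoxide), then C11 shifts from C12 to C13 and ring C contracts from six to five carbons.
3. Enabling feature: rings C (C8, C9=C11, C13, C14) and D (C8, C15, C16, C12, C13, C14) are the six ring-C carbons of a podocarpane, oxygenated 1,3 at C12 and C14, bridged C8→C12 by the C15–C16 ethano unit, with C11 moved from C12 to C13; a cyclohexenone with a leaving group at C13 is therefore a direct precursor.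
4. 15 ⇐ dienone 9 (conjugate epoxidation, chloride opening, silylation, ozonolysis, iodination) ⇐ phenol 7 by oxidative dearomative allylation, which makes the C8 quaternary centre.
5. 7 ⇐ dehydroabietic acid 1, which supplies rings A and B, the C4, C5 and C10 stereocentres and all six ring-C carbons; ring order: A and B from the pool, then D and C together in step 12.

Key step: step 12

Remark: podocarpane numbering is used throughout (C18 = CH2O on C4; C15 and C16 = the two carbons added at C8; C17 = the acetoxymethyl carbon on C12), α means the face opposite the C10 methyl group, and commercial dehydroabietic acid is taken to be the 4α-carboxylic acid.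

**Route**

Step 1
Reactants: 1 dehydroabietic acid
Product: 2 methyl dehydroabietate
Conditions: MeI, K2CO3, DMF, 23 °C
Reagents that add atoms: iodomethane (CI)
Why: SN2 O-alkylation of the carboxylate (esterification) masks the hindered C18 acid for the Lewis-acid steps that follow and touches no stereocentre.

Step 2
Reactants: 2 methyl dehydroabietate
Product: 3 methyl 12-acetylabieta-8,11,13-trien-18-oate
Conditions: AcCl, AlCl3, CH2Cl2, 0 → 23 °C
Reagents that add atoms: acetyl chloride (CC(Cl)=O)
Why: Friedel–Crafts acylation should go to C12, the only unhindered position ortho to the isopropyl group, because C11 and C14 are blocked by the peri substituents.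

Step 3
Reactants: 3 methyl 12-acetylabieta-8,11,13-trien-18-oate
Product: 5 methyl 12-hydroxyabieta-8,11,13-trien-18-oate, via aryl acetate 4 (not isolated)
Conditions: mCPBA, CF3CO2H (cat.), CH2Cl2, 23 °C; then K2CO3, MeOH, 23 °C
Reagents that add atoms: 3-chloroperoxybenzoic acid (OOC(=O)c1cccc(Cl)c1)
Why: Baeyer–Villiger oxidation of the aryl methyl ketone with migration of the electron-rich aryl group should give the aryl acetate, which methanolysis converts into the C12 phenol.

Step 4
Reactants: 5 methyl 12-hydroxyabieta-8,11,13-trien-18-oate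
Product: 6 methyl 12-hydroxypodocarpa-8,11,13-trien-18-oate
Conditions: AlCl3, toluene, 23 → 60 °C
Reagents that add atoms: none
Why: Retro-Friedel–Crafts transalkylation should remove the isopropyl group, since ipso-protonation at C13 is activated by the ortho hydroxyl and toluene traps the isopropyl cation (as in the dealkylation of thymol to m-cresol), while C4, C5 and C10 stay untouched.

Step 5
Reactants: 6 methyl 12-hydroxypodocarpa-8,11,13-trien-18-oate
Product: 7 podocarpa-8,11,13-triene-12,18-diol
Conditions: LiAlH4, THF, 0 → 66 °C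
Reagents that add atoms: none
Why: Hydride reduction of the neopentyl methyl ester should give the primary C18 alcohol while the phenol is carried through as its aluminate.

Step 6
Reactants: 7 podocarpa-8,11,13-triene-12,18-diol; 8 allyltrimethylsilane
Product: 9 8α-allyl-18-hydroxypodocarpa-9(11),13-dien-12-one
Conditions: PhI(OAc)2, allylSiMe3 (5 equiv), (CF3)2CHOH–CH2Cl2, −20 °C
Reagents that add atoms: allyltrimethylsilane (C=CC[Si](C)(C)C)
Why: Oxidative dearomatization with Hosomi–Sakurai-type trapping should place the allyl group on the para carbon C8 of the phenoxenium ion from the α-face, anti to the axial C10 methyl group, which sets the C8 quaternary stereocentre of a cyclohexa-2,5-dienone.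

Step 7
Reactants: 9 8α-allyl-18-hydroxypodocarpa-9(11),13-dien-12-one
Product: 10 8α-allyl-13β,14β-epoxy-18-hydroxypodocarp-9(11)-en-12-one
Conditions: H2O2 (30% aq), NaOH, MeOH, 0 °C
Reagents that add atoms: hydrogen peroxide (OO)
Why: Weitz–Scheffer nucleophilic epoxidation should attack only the disubstituted C13=C14 enone (C9 is a fully substituted β-carbon) on the face anti to the C8 allyl group, as in the 1α,2α-epoxidation of steroidal 1,4-dien-3-ones, which sets C13 and C14 with the oxygen β.

Step 8
Reactants: 10 8α-allyl-13β,14β-epoxy-18-hydroxypodocarp-9(11)-en-12-one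
Product: 11 8α-allyl-13α-chloro-14β,18-dihydroxypodocarp-9(11)-en-12-one
Conditions: LiCl, AcOH, THF, 0 → 23 °C
Reagents that add atoms: lithium chloride ([Li+].[Cl-])
Why: Halide opening of the α,β-epoxy ketone by SN2 attack at the α-keto carbon C13 (C14 is neopentyl) should proceed with inversion and give the trans-chlorohydrin with 13α-Cl and 14β-OH.

Step 9
Reactants: 11 8α-allyl-13α-chloro-14β,18-dihydroxypodocarp-9(11)-en-12-one
Product: 12 8α-allyl-13α-chloro-14β,18-bis(tert-butyldimethylsilyloxy)podocarp-9(11)-en-12-one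
Conditions: TBSOTf (2.5 equiv), 2,6-lutidine, CH2Cl2, −78 → 0 °C
Reagents that add atoms: tert-butyldimethylsilyl trifluoromethanesulfonate (CC(C)(C)[Si](C)(C)OS(=O)(=O)C(F)(F)F)
Why: Silyl triflate silylation should protect both the hindered secondary C14 hydroxyl and the primary C18 hydroxyl and so shut down retro-aldol and proton-quench pathways in later steps.

Step 10
Reactants: 12 8α-allyl-13α-chloro-14β,18-bis(tert-butyldimethylsilyloxy)podocarp-9(11)-en-12-one
Product: 14 13α-chloro-8α-(2-hydroxyethyl)-14β,18-bis(tert-butyldimethylsilyloxy)podocarp-9(11)-en-12-one, via aldehyde 13 (not isolated)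
Conditions: O3, CH2Cl2, −78 °C (Sudan Red 7B end point); PPh3; then NaBH(OAc)3, AcOH, 23 °C
Reagents that add atoms: ozone ([O-][O+]=O)
Why: Ozonolysis should cleave only the electron-rich terminal alkene (the C9=C11 enone alkene is deactivated and flanked by two quaternary carbons), and NaBH(OAc)3 should reduce the aldehyde but not the conjugated ketone.

Step 11
Reactants: 14 13α-chloro-8α-(2-hydroxyethyl)-14β,18-bis(tert-butyldimethylsilyloxy)podocarp-9(11)-en-12-one
Product: 15 13α-chloro-8α-(2-iodoethyl)-14β,18-bis(tert-butyldimethylsilyloxy)podocarp-9(11)-en-12-one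
Conditions: I2, PPh3, imidazole, CH2Cl2, 0 °C
Reagents that add atoms: iodine (II)
Why: Appel-type iodination should convert the unhindered primary alcohol into the primary iodide by SN2 displacement of the alkoxyphosphonium group.

Step 12
Reactants: 15 13α-chloro-8α-(2-iodoethyl)-14β,18-bis(tert-butyldimethylsilyloxy)podocarp-9(11)-en-12-one
Product: 18 tetracyclic 12-ketone with ring C = C8, C9=C11, C13, C14 and ring D = C8, C15, C16, C12, C13, C14 and with 14,18-bis(tert-butyldimethylsilyloxy) groups (C14 oxygen syn to the C9=C11 bridge), via alkyllithium 16 (not isolated), via lithium bicyclo[2.2.2]octenolate 17 (not isolated)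
Conditions: t-BuLi (2.1 equiv), Et2O–pentane, −100 → −78 °C; then MgBr2·OEt2, THF, −78 → 40 °C
Reagents that add atoms: none
Why: t-BuLi should exchange the primary iodide faster than it attacks the hindered α-chloro enone, and the C16 carbanion, held on the α-face by the C8 stereocentre, should add across ring C to the C12 carbonyl to give the bridgehead alkoxide 17 of a bicyclo[2.2.2]oct-5-ene; on warming with MgBr2 this alkoxide should push out the C13 chloride while C11 migrates from C12 to C13 (halohydrin semipinacol 1,2-vinyl shift), which gives ketone 18. The closest known reactions are the iodine–lithium-exchange (Barbier-type) cyclisation of iodoalkyl ketones to bridgehead alcohols, the semipinacol rearrangement of metal alkoxides formed from α-chloro ketones and organometallics, and the pinacol-type shift of bicyclo[2.2.2]octenyl to bicyclo[3.2.1]octenyl systems driven by a bridgehead oxygen. Ring D closes by 6-exo-trig addition of C16 to C12=O (the C16–C12 bond), and ring C is made by contraction from six to five members through the anti 1,2-shift that forms the C11–C13 bond. C13 is set by inversion, because C11 enters on the face opposite the departing 13α-chloride; C8 and C14 are carried through unchanged and C12 becomes a ketone. The step needs C11 and not C16 to migrate, and needs no epoxide formation or direct alkylation at C13: the 13α-chlorine lies on the side of the new ethano bridge, so only the C12–C11 bond is antiperiplanar to C–Cl, the bridgehead oxygen is gauche to it, and the α-tethered carbanion cannot reach the back side of the C–Cl bond.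

Step 13
Reactants: 18 tetracyclic 12-ketone; 19 trimethylsulfonium iodide
Product: 20 C12 spiro-epoxide of 18 (C17H2 axial, syn to the C14 bridge; oxygen equatorial)
Conditions: Me3S+ I−, KN(SiMe3)2, THF, −10 → 23 °C
Reagents that add atoms: trimethylsulfonium iodide (C[S+](C)C.[I-])
Why: In the Corey–Chaykovsky epoxidation the unstabilised sulfonium ylide should add irreversibly to the C12 ketone from the exo face (axial attack, syn to the one-carbon bridge, whose substituent on that side is hydrogen), so the new CH2 is axial and the oxygen equatorial at C12.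

Step 14
Reactants: 20 C12 spiro-epoxide; 21 acetic acid
Product: 22 14,18-bis-O-(tert-butyldimethylsilyl)botryotin E
Conditions: AcOH, CsOAc, DMF, 90 °C
Reagents that add atoms: acetic acid (CC(O)=O)
Why: Acetate should open the spiro-epoxide by SN2 attack at the primary carbon C17, leaving the tertiary C12–O bond and its configuration intact and giving the tertiary alcohol with the primary acetate.

Step 15
Reactants: 22 14,18-bis-O-(tert-butyldimethylsilyl)botryotin E
Product: 23 botryotin E
Conditions: HF·pyridine, THF–pyridine, 0 → 40 °C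
Reagents that add atoms: none
Why: Fluoride-mediated desilylation under buffered, non-basic conditions should free the C14 and C18 hydroxyls without cleaving or migrating the primary acetate.

**Compound list**

1 | dehydroabietic acid (abieta-8,11,13-trien-18-oic acid) | CC(C)c1cc2CC[C@H]3[C@](C)(C(O)=O)CCC[C@]3(C)c2cc1 | starting material
2 | methyl dehydroabietate | CC(C)c1cc2CC[C@H]3[C@](C)(C(=O)OC)CCC[C@]3(C)c2cc1 | intermediate
3 | methyl 12-acetylabieta-8,11,13-trien-18-oate | CC(C)c1cc2CC[C@H]3[C@](C)(C(=O)OC)CCC[C@]3(C)c2cc1C(C)=O | intermediate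
4 | methyl 12-acetoxyabieta-8,11,13-trien-18-oate (aryl acetate) | CC(C)c1cc2CC[C@H]3[C@](C)(C(=O)OC)CCC[C@]3(C)c2cc1OC(C)=O | intermediate
5 | methyl 12-hydroxyabieta-8,11,13-trien-18-oate | CC(C)c1cc2CC[C@H]3[C@](C)(C(=O)OC)CCC[C@]3(C)c2cc1O | intermediate
6 | methyl 12-hydroxypodocarpa-8,11,13-trien-18-oate | Oc1ccc2CC[C@H]3[C@](C)(C(=O)OC)CCC[C@]3(C)c2c1 | intermediate
7 | podocarpa-8,11,13-triene-12,18-diol | Oc1ccc2CC[C@H]3[C@](C)(CO)CCC[C@]3(C)c2c1 | intermediate
8 | allyltrimethylsilane | C=CC[Si](C)(C)C | starting material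
9 | 8α-allyl-18-hydroxypodocarpa-9(11),13-dien-12-one | C=CC[C@]12CC[C@H]3[C@](C)(CO)CCC[C@]3(C)C1=CC(=O)C=C2 | intermediate
10 | 8α-allyl-13β,14β-epoxy-18-hydroxypodocarp-9(11)-en-12-one | C=CC[C@]12CC[C@H]3[C@](C)(CO)CCC[C@]3(C)C1=CC(=O)[C@H]4O[C@H]42 | intermediate
11 | 8α-allyl-13α-chloro-14β,18-dihydroxypodocarp-9(11)-en-12-one | C=CC[C@]12CC[C@H]3[C@](C)(CO)CCC[C@]3(C)C1=CC(=O)[C@H](Cl)[C@H]2O | intermediate
12 | 8α-allyl-13α-chloro-14β,18-bis(tert-butyldimethylsilyloxy)podocarp-9(11)-en-12-one | C=CC[C@]12CC[C@H]3[C@](C)(CO[Si](C)(C)C(C)(C)C)CCC[C@]3(C)C1=CC(=O)[C@H](Cl)[C@H]2O[Si](C)(C)C(C)(C)C | intermediate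
13 | 13α-chloro-8α-(2-oxoethyl)-14β,18-bis(tert-butyldimethylsilyloxy)podocarp-9(11)-en-12-one (aldehyde) | O=CC[C@]12CC[C@H]3[C@](C)(CO[Si](C)(C)C(C)(C)C)CCC[C@]3(C)C1=CC(=O)[C@H](Cl)[C@H]2O[Si](C)(C)C(C)(C)C | intermediate
14 | 13α-chloro-8α-(2-hydroxyethyl)-14β,18-bis(tert-butyldimethylsilyloxy)podocarp-9(11)-en-12-one | OCC[C@]12CC[C@H]3[C@](C)(CO[Si](C)(C)C(C)(C)C)CCC[C@]3(C)C1=CC(=O)[C@H](Cl)[C@H]2O[Si](C)(C)C(C)(C)C | intermediate
15 | 13α-chloro-8α-(2-iodoethyl)-14β,18-bis(tert-butyldimethylsilyloxy)podocarp-9(11)-en-12-one | ICC[C@]12CC[C@H]3[C@](C)(CO[Si](C)(C)C(C)(C)C)CCC[C@]3(C)C1=CC(=O)[C@H](Cl)[C@H]2O[Si](C)(C)C(C)(C)C | intermediate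
16 | 8α-(2-lithioethyl) analogue of 15 (alkyllithium) | [Li]CC[C@]12CC[C@H]3[C@](C)(CO[Si](C)(C)C(C)(C)C)CCC[C@]3(C)C1=CC(=O)[C@H](Cl)[C@H]2O[Si](C)(C)C(C)(C)C | intermediate
17 | lithium alkoxide of the 8α,12α-ethano-bridged 13α-chloro-14β,18-bis(tert-butyldimethylsilyloxy)podocarp-9(11)-en-12-ol (bicyclo[2.2.2]oct-5-en-1-olate; chlorine on the side of the ethano bridge) | [Li]O[C@]12CC[C@@]3(CC[C@H]4[C@](C)(CO[Si](C)(C)C(C)(C)C)CCC[C@]4(C)C3=C1)[C@H](O[Si](C)(C)C(C)(C)C)[C@H]2Cl | intermediate
18 | tetracyclic 12-ketone: bicyclo[3.2.1]oct-6-en-2-one core (C12=O in ring D, C9=C11 bridge, C14 silyloxy syn to that bridge), 14,18-bis(tert-butyldimethylsilyl) ether | O=C1CC[C@]23CC[C@H]4[C@](C)(CO[Si](C)(C)C(C)(C)C)CCC[C@]4(C)C2=C[C@H]1[C@H]3O[Si](C)(C)C(C)(C)C | intermediate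
19 | trimethylsulfonium iodide | C[S+](C)C.[I-] | starting material
20 | C12 spiro-epoxide of 18 (C17H2 axial, oxygen equatorial) | C1O[C@@]12CC[C@]34CC[C@H]5[C@](C)(CO[Si](C)(C)C(C)(C)C)CCC[C@]5(C)C3=C[C@H]2[C@H]4O[Si](C)(C)C(C)(C)C | intermediate
21 | acetic acid | CC(O)=O | starting material
22 | 14,18-bis-O-(tert-butyldimethylsilyl)botryotin E | CC(=O)OC[C@@]1(O)CC[C@]23CC[C@H]4[C@](C)(CO[Si](C)(C)C(C)(C)C)CCC[C@]4(C)C2=C[C@H]1[C@H]3O[Si](C)(C)C(C)(C)C | intermediate
23 | botryotin E | CC(=O)OC[C@@]1(O)CC[C@]23CC[C@H]4[C@](C)(CO)CCC[C@]4(C)C2=C[C@H]1[C@H]3O | target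

**Summary and risks**

Total step count: 15. Longest linear sequence: 15 steps (from dehydroabietic acid).

Steps most likely to fail:

Step 12. The iodine–lithium exchange may be outrun by enolisation of, or attack at, the α-chloro ketone, or the bridgehead alkoxide may not rearrange. Fallback (ring contraction first, then ring D by acyl substitution): from 12, NaOMe in MeOH at 0 °C adds to the C12 carbonyl and the adduct undergoes the quasi-Favorskii (semibenzilic) shift of C11 from C12 to C13 with loss of chloride, which is possible because C11 carries no enolisable hydrogen; this gives the ring-contracted cyclopentene methyl ester F1. Ozonolysis (O3; PPh3) and NaBH(OAc)3 reduction give the primary alcohol F2, and I2, PPh3 and imidazole give the iodide F3. t-BuLi at −100 °C then effects iodine–lithium exchange and intramolecular acyl substitution on the methyl ester (Parham-type cyclisation), which forms the C16–C12 bond and comes back to the route at ketone 18.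

Step 6. The allylsilane may attack the ortho positions, the dienone may undergo dienone–phenol rearrangement in the acidic medium, or facial selectivity at C8 may be poor. Fallback (sigmatropic delivery in place of cation capture): from 7, Br2 (2 equiv) in AcOH gives 11,13-dibromopodocarpa-8,11,13-triene-12,18-diol F4, and allyl bromide with K2CO3 gives the allyl aryl ether F5. Heating in N,N-diethylaniline at 190 °C brings about the para-Claisen rearrangement (ortho-Claisen, then Cope, both ortho positions being blocked), which should place the allyl group on C8 from the less hindered α-face and give the dibromodienone F6. Hydrodebromination with Bu3SnH and Pd(PPh3)4 comes back to the route at dienone 9.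

Step 7. Facial selectivity of the conjugate epoxidation may be poor; attack syn to the C8 side chain would give the wrong C13/C14 pair. Fallback (hydroxyl-directed oxygen delivery): from 9, Luche reduction (NaBH4, CeCl3·7H2O, MeOH) gives the bis-allylic alcohols, from which the 12β-alcohol F7 is separated while the 12α-epimer is returned to 9 with MnO2. VO(acac)2 and t-BuOOH then epoxidise the less hindered C13=C14 alkene syn to the hydroxyl to give the epoxy alcohol F8, and MnO2 oxidation comes back to the route at epoxy enone 10.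

Further compounds
F1 | step 12 | ring-contracted methyl ester: 8α-allyl cyclopentene (C8, C9=C11, C13, C14) with CO2Me on C13, 14β,18-bis(tert-butyldimethylsilyl) ether | C=CC[C@]12CC[C@H]3[C@](C)(CO[Si](C)(C)C(C)(C)C)CCC[C@]3(C)C1=C[C@H](C(=O)OC)[C@H]2O[Si](C)(C)C(C)(C)C
F2 | step 12 | 8α-(2-hydroxyethyl) analogue of F1 (primary alcohol) | OCC[C@]12CC[C@H]3[C@](C)(CO[Si](C)(C)C(C)(C)C)CCC[C@]3(C)C1=C[C@H](C(=O)OC)[C@H]2O[Si](C)(C)C(C)(C)C
F3 | step 12 | 8α-(2-iodoethyl) analogue of F1 (iodide) | ICC[C@]12CC[C@H]3[C@](C)(CO[Si](C)(C)C(C)(C)C)CCC[C@]3(C)C1=C[C@H](C(=O)OC)[C@H]2O[Si](C)(C)C(C)(C)C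
F4 | step 6 | 11,13-dibromopodocarpa-8,11,13-triene-12,18-diol | Oc1c(Br)cc2CC[C@H]3[C@](C)(CO)CCC[C@]3(C)c2c1Br
F5 | step 6 | 12-allyloxy-11,13-dibromopodocarpa-8,11,13-trien-18-ol (allyl aryl ether) | C=CCOc1c(Br)cc2CC[C@H]3[C@](C)(CO)CCC[C@]3(C)c2c1Br
F6 | step 6 | 8α-allyl-11,13-dibromo-18-hydroxypodocarpa-9(11),13-dien-12-one (dibromodienone) | C=CC[C@]12CC[C@H]3[C@](C)(CO)CCC[C@]3(C)C1=C(Br)C(=O)C(Br)=C2
F7 | step 7 | 8α-allylpodocarpa-9(11),13-diene-12β,18-diol | C=CC[C@]12CC[C@H]3[C@](C)(CO)CCC[C@]3(C)C1=C[C@@H](O)C=C2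
F8 | step 7 | 8α-allyl-13β,14β-epoxypodocarp-9(11)-ene-12β,18-diol | C=CC[C@]12CC[C@H]3[C@](C)(CO)CCC[C@]3(C)C1=C[C@@H](O)[C@H]4O[C@H]42
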